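**Assumption:** prostanoid numbering is used for positions in all intermediates (C1 = ester carbon, C8–C12 = ring, C20 = ω‑methyl); the target is methyl (5R,6S,7Z,12R,14Z,17Z)‑10‑bromo‑5,6,12‑trihydroxy‑9‑oxoprosta‑7,10,14,17‑tetraenoate.

## Retrosynthetic overview

1. The only carbocycle is closed late by C8–C12 bond formation: 4π‑conrotatory electrocyclisation of a 2‑hydroxypentadienyl cation (C8–C12), the same event that closes the allene‑oxide‑derived oxidopentadienyl cation in the proposed clavulone/punaglandin biosynthesis. The cation comes from a fully substituted 2‑furylcarbinol and water (Piancatelli), so C9=O, C10–Br, C12–OH and the ω‑chain are in place at ring closure.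
2. C7=C8 (7Z) and the free 6‑OH arise together by E1cB opening of a 6,7‑acetonide after the ring is formed.
3. The furylcarbinol comes from a 3‑bromo‑5‑octadienyl‑2‑furyllithium and a D‑ribonolactone‑derived lactone (C5–C8 and the 5R,6S diol from D‑ribose; C1–C3 by Giese addition to methyl acrylate).
4. The ω‑chain comes from a skipped diyne (Lindlar) as the (2Z,5Z)‑octadienyl bromide, which alkylates lithiated 2,3‑dibromofuran.
5. Ring order: furan and lactone/dioxolane are bought and consumed; the cyclopentenone is the only ring made (step 8).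

## Route

Step 1
Reactants: 1 prop‑2‑yn‑1‑ol; 2 1‑bromopent‑2‑yne
Product: 3 octa‑2,5‑diyn‑1‑ol
Conditions: CuI (1 equiv), NaI (1 equiv), K2CO3 (1.5 equiv), DMF, 23 °C
Reagents that add atoms: none
Why: Copper(I)‑mediated alkyne–propargyl halide coupling, in which the copper acetylide of 1 displaces bromide from 2 under carbonate conditions mild enough not to isomerise the skipped diyne.

Step 2
Reactants: 3 octa‑2,5‑diyn‑1‑ol
Product: 4 (2Z,5Z)‑octa‑2,5‑dien‑1‑ol
Conditions: H2 (1 atm), Lindlar catalyst, quinoline, EtOAc, 0 → 23 °C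
Reagents that add atoms: none
Why: Lindlar semi‑hydrogenation delivers H2 syn to each alkyne on the poisoned Pd surface and stops at the alkene, which sets both Z double bonds (future C14 and C17).

Step 3
Reactants: 4 (2Z,5Z)‑octa‑2,5‑dien‑1‑ol
Product: 5 (2Z,5Z)‑1‑bromoocta‑2,5‑diene
Conditions: PBr3 (0.4 equiv), pyridine (cat.), Et2O, −20 → 0 °C; used at once
Reagents that add atoms: phosphorus tribromide, BrP(Br)Br
Why: Bromination of a primary allylic alcohol through its phosphite ester proceeds by SN2 at low temperature without allylic transposition or loss of Z geometry.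

Step 4
Reactants: 6 2,3‑dibromofuran; 5 (2Z,5Z)‑1‑bromoocta‑2,5‑diene
Product: 8 2,3‑dibromo‑5‑[(2Z,5Z)‑octa‑2,5‑dien‑1‑yl]furan, via dibromofuryllithium 7 (not isolated)
Conditions: LDA (1.05 equiv), THF, −78 °C (6 added to the base); then 5, −78 → −20 °C
Reagents that add atoms: none
Why: Directed α‑lithiation of 6 at its only free α‑position, then SN2 alkylation of the furyllithium with the primary allylic bromide (as in 2‑furyllithium/prenyl bromide couplings), places the ω‑chain on the future C12 and keeps both bromines.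

Step 5
Reactants: 9 2,3‑O‑isopropylidene‑D‑ribono‑1,4‑lactone
Product: 10 5‑deoxy‑5‑iodo‑2,3‑O‑isopropylidene‑D‑ribono‑1,4‑lactone
Conditions: I2 (1.3 equiv), PPh3 (1.3 equiv), imidazole (2.5 equiv), toluene, 70 °C
Reagents that add atoms: iodine, II
Why: Appel‑type (Garegg–Samuelsson) iodination converts only the primary alcohol and leaves the three ribose stereocentres (future C5, C6, C7) untouched.

Step 6
Reactants: 10 5‑deoxy‑5‑iodo‑2,3‑O‑isopropylidene‑D‑ribono‑1,4‑lactone; 11 methyl acrylate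
Product: 12 methyl 4‑[(3aR,6R,6aR)‑2,2‑dimethyl‑4‑oxotetrahydrofuro[3,4‑d][1,3]dioxol‑6‑yl]butanoate
Conditions: (TMS)3SiH (1.3 equiv, syringe pump), AIBN (10 mol %), 11 (5 equiv), toluene, 80 °C
Reagents that add atoms: none
Why: Giese radical conjugate addition, in which the primary radical from iodine abstraction adds to the acrylate and the adduct radical is reduced by the silane, installs C1–C3 in one step at a non‑stereogenic carbon and avoids the reductive β‑elimination that zinc or SN2 conditions would cause.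

Step 7
Reactants: 8 2,3‑dibromo‑5‑[(2Z,5Z)‑octa‑2,5‑dien‑1‑yl]furan; 12 methyl 4‑[(3aR,6R,6aR)‑2,2‑dimethyl‑4‑oxotetrahydrofuro[3,4‑d][1,3]dioxol‑6‑yl]butanoate
Product: 15 methyl (5R)‑5‑[(4R,5S)‑5‑[(RS)‑{3‑bromo‑5‑[(2Z,5Z)‑octa‑2,5‑dien‑1‑yl]furan‑2‑yl}(hydroxy)methyl]‑2,2‑dimethyl‑1,3‑dioxolan‑4‑yl]‑5‑hydroxypentanoate, via furyllithium 13 (not isolated), via lactol 14 (not isolated)
Conditions: n‑BuLi (1.0 equiv), THF, −78 °C, 15 min; 12 (0.95 equiv), −78 °C; then MeOH, NaBH4 (2 equiv), −78 → 0 °C; aq. NH4Cl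
Reagents that add atoms: none
Why: Selective Br/Li exchange at the α‑bromine gives 13 (bromine kept at the future C10), which adds once to the activated α‑alkoxy γ‑lactone much faster than to the remote methyl ester at −78 °C, and NaBH4 then reduces the ring‑opened furyl ketone in the same flask (aryllithium–lactone addition/hydride reduction as in C‑nucleoside synthesis); C8 forms as an epimer mixture, which does not matter because C8 is ionised in step 8.

Step 8
Reactants: 15 methyl (5R)‑5‑[(4R,5S)‑5‑[(RS)‑{3‑bromo‑5‑[(2Z,5Z)‑octa‑2,5‑dien‑1‑yl]furan‑2‑yl}(hydroxy)methyl]‑2,2‑dimethyl‑1,3‑dioxolan‑4‑yl]‑5‑hydroxypentanoate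
Product: 16 methyl (5R)‑5‑[(4R,5S)‑5‑[(1S,5S)‑3‑bromo‑5‑hydroxy‑5‑[(2Z,5Z)‑octa‑2,5‑dien‑1‑yl]‑2‑oxocyclopent‑3‑en‑1‑yl]‑2,2‑dimethyl‑1,3‑dioxolan‑4‑yl]‑5‑hydroxypentanoate
Conditions: ZnCl2 (2 equiv), acetone/H2O (2:1), 60 °C, pH ≈ 5–6
Reagents that add atoms: water, O
Why: Piancatelli rearrangement, in which ionisation at C8, attack of water at the alkyl‑bearing furan carbon and ring opening give the 2‑hydroxypentadienyl cation over C8–C12 that closes by thermal 4π conrotation to the C8–C12 bond with C7 and the C12 hydroxyl outward (C8/C12 trans); the sense of conrotation is set by the C7 dioxolane stereocentre (C7–O inside and hydrogen‑bonded to the C9 hydroxyl, bond formation anti to C6) and is predicted to give the target's 12R arrangement (CIP label S in 16), while C8 is removed in step 9.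

Step 9
Reactants: 16 methyl (5R)‑5‑[(4R,5S)‑5‑[(1S,5S)‑3‑bromo‑5‑hydroxy‑5‑[(2Z,5Z)‑octa‑2,5‑dien‑1‑yl]‑2‑oxocyclopent‑3‑en‑1‑yl]‑2,2‑dimethyl‑1,3‑dioxolan‑4‑yl]‑5‑hydroxypentanoate
Product: 17 methyl (5R,6S,7Z)‑7‑[(2R)‑4‑bromo‑2‑hydroxy‑2‑[(2Z,5Z)‑octa‑2,5‑dien‑1‑yl]‑5‑oxocyclopent‑3‑en‑1‑ylidene]‑5,6‑dihydroxyheptanoate
Conditions: MgBr2·OEt2 (2 equiv), i‑Pr2NEt (3 equiv), CH2Cl2, −20 → 0 °C; pH 7 phosphate buffer
Reagents that add atoms: none
Why: E1cB (retro‑oxa‑Michael) elimination under soft enolisation, in which the magnesium enolate of the C9 ketone expels the C7 acetonide oxygen and the hemiketal alkoxide loses acetone to free the 6‑OH; chelation of Mg between the enolate oxygen and the dioxolane oxygens holds C6 on the carbonyl side so the 7Z alkene is expected to predominate, and C5, C6 and C12 are not touched.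

## Compound list

1 | prop‑2‑yn‑1‑ol | C#CCO | starting material
2 | 1‑bromopent‑2‑yne | CCC#CCBr | starting material
3 | octa‑2,5‑diyn‑1‑ol | CCC#CCC#CCO | intermediate
4 | (2Z,5Z)‑octa‑2,5‑dien‑1‑ol | CC/C=C\C/C=C\CO | intermediate
5 | (2Z,5Z)‑1‑bromoocta‑2,5‑diene | CC/C=C\C/C=C\CBr | intermediate
6 | 2,3‑dibromofuran | Brc1ccoc1Br | starting material
7 | (4,5‑dibromofuran‑2‑yl)lithium | [Li]c1cc(Br)c(Br)o1 | intermediate
8 | 2,3‑dibromo‑5‑[(2Z,5Z)‑octa‑2,5‑dien‑1‑yl]furan | CC/C=C\C/C=C\Cc1cc(Br)c(Br)o1 | intermediate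
9 | 2,3‑O‑isopropylidene‑D‑ribono‑1,4‑lactone, (3aR,6R,6aR)‑6‑(hydroxymethyl)‑2,2‑dimethyldihydrofuro[3,4‑d][1,3]dioxol‑4(3aH)‑one | O=C1O[C@H](CO)[C@H]2OC(C)(C)O[C@@H]12 | starting material
10 | 5‑deoxy‑5‑iodo‑2,3‑O‑isopropylidene‑D‑ribono‑1,4‑lactone | O=C1O[C@H](CI)[C@H]2OC(C)(C)O[C@@H]12 | intermediate
11 | methyl acrylate | C=CC(=O)OC | starting material
12 | methyl 4‑[(3aR,6R,6aR)‑2,2‑dimethyl‑4‑oxotetrahydrofuro[3,4‑d][1,3]dioxol‑6‑yl]butanoate | O=C1O[C@H](CCCC(=O)OC)[C@H]2OC(C)(C)O[C@@H]12 | intermediate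
13 | {3‑bromo‑5‑[(2Z,5Z)‑octa‑2,5‑dien‑1‑yl]furan‑2‑yl}lithium | [Li]c1oc(C/C=C\C/C=C\CC)cc1Br | intermediate
14 | 1‑C‑{3‑bromo‑5‑[(2Z,5Z)‑octa‑2,5‑dien‑1‑yl]furan‑2‑yl}‑5‑deoxy‑5‑(2‑methoxycarbonylethyl)‑2,3‑O‑isopropylidene‑D‑ribofuranose (lactol, both anomers) | OC1(c2oc(C/C=C\C/C=C\CC)cc2Br)O[C@H](CCCC(=O)OC)[C@H]2OC(C)(C)O[C@@H]12 | intermediate
15 | methyl (5R)‑5‑[(4R,5S)‑5‑[(RS)‑{3‑bromo‑5‑[(2Z,5Z)‑octa‑2,5‑dien‑1‑yl]furan‑2‑yl}(hydroxy)methyl]‑2,2‑dimethyl‑1,3‑dioxolan‑4‑yl]‑5‑hydroxypentanoate (both C8 epimers) | COC(=O)CCC[C@@H](O)[C@H]1OC(C)(C)O[C@H]1C(O)c1oc(C/C=C\C/C=C\CC)cc1Br | intermediate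
16 | methyl (5R)‑5‑[(4R,5S)‑5‑[(1S,5S)‑3‑bromo‑5‑hydroxy‑5‑[(2Z,5Z)‑octa‑2,5‑dien‑1‑yl]‑2‑oxocyclopent‑3‑en‑1‑yl]‑2,2‑dimethyl‑1,3‑dioxolan‑4‑yl]‑5‑hydroxypentanoate (8,12‑trans) | COC(=O)CCC[C@@H](O)[C@H]1OC(C)(C)O[C@H]1[C@@H]2C(=O)C(Br)=C[C@]2(O)C/C=C\C/C=C\CC | intermediate
17 | methyl (5R,6S,7Z)‑7‑[(2R)‑4‑bromo‑2‑hydroxy‑2‑[(2Z,5Z)‑octa‑2,5‑dien‑1‑yl]‑5‑oxocyclopent‑3‑en‑1‑ylidene]‑5,6‑dihydroxyheptanoate | CC/C=C\C/C=C\C[C@@]1(O)C=C(Br)C(=O)/C1=C\[C@H](O)[C@H](O)CCCC(=O)OC | target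

## Step count and risks

Total steps: 9. Longest linear sequence: 7 (steps 1–4, 7–9); steps 5–6 form the second branch.

**Step 8 (most likely to fail).** The furfuryl cation is destabilised by the C7 oxygen and the ring bromine, and it can be trapped reversibly by the 5‑OH. Water must attack a substituted furan carbon, and the δ‑hydroxy ester can lactonise in warm aqueous Lewis acid. The C12 configuration rests on two assumptions: the hydroxyl‑outward cation geometry of the parent rearrangement, and the torquoselectivity model; if either fails, the 12‑epimer dominates. That epimer is a diastereomer of 17 and is separable. Fallback, setting out from 15 and returning at 16: cyclodehydrate 15 (cat. CSA, 4 Å sieves, CH2Cl2, 0 °C) to the C‑furanoside F1. Rearrange this isolated furfuryl ether at 23 °C in chloroform containing about 3 equiv of water with a chiral BINOL‑derived N‑triflylphosphoramide (10 mol %). The chiral counter‑anion, not C7, then steers the conrotation (both acid enantiomers are tried to find the matched case), and the conditions are anhydrous enough to spare the acetonide and ester; the product is 16.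

**Step 9.** Dehydrations of related aldols in the punaglandin series give 7E/7Z mixtures, so the chelation‑based Z preference is not assured. Fallback, setting out from 16 and returning at 17: run the elimination with DBU alone (CH2Cl2, 0 °C) and isolate the 7E isomer F2. Isomerise it photochemically (365 nm, benzene, 10 °C) to a Z‑enriched mixture in which 17 is favoured by the O6–H···O=C9 hydrogen bond. Separate 17 and recycle the recovered 7E material.

**Step 7.** The furyllithium may attack the methyl ester, or enolise the lactone with loss of the acetonide. Fallback, setting out from 8 and 9 and returning at 15: move the coupling ahead of the chain extension. Deprotonate hydroxy lactone 9 with LiHMDS (1 equiv), add 13 (made from 8 as in step 7) at −78 °C and reduce in the same flask with NaBH4 to the triol F3. Iodinate the primary hydroxyl selectively (I2, PPh3, imidazole, THF, 0 °C) to the iodo diol F4. Run the Giese addition of F4 to methyl acrylate 11 ((TMS)3SiH, AIBN, 80 °C) to reach 15.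

## Further compounds

F1 | step 8 | 1,4‑anhydro‑1‑C‑{3‑bromo‑5‑[(2Z,5Z)‑octa‑2,5‑dien‑1‑yl]furan‑2‑yl}‑5‑deoxy‑5‑(2‑methoxycarbonylethyl)‑2,3‑O‑isopropylidene‑D‑ribitol (C‑furanoside, both C1 anomers) | COC(=O)CCC[C@H]1OC(c2oc(C/C=C\C/C=C\CC)cc2Br)[C@@H]2OC(C)(C)O[C@H]12
F2 | step 9 | methyl (5R,6S,7E,12R,14Z,17Z)‑10‑bromo‑5,6,12‑trihydroxy‑9‑oxoprosta‑7,10,14,17‑tetraenoate (7E isomer of 17) | CC/C=C\C/C=C\C[C@@]1(O)C=C(Br)C(=O)/C1=C/[C@H](O)[C@H](O)CCCC(=O)OC
F3 | step 7 | 1‑C‑{3‑bromo‑5‑[(2Z,5Z)‑octa‑2,5‑dien‑1‑yl]furan‑2‑yl}‑2,3‑O‑isopropylidene‑D‑ribitol (triol, both C1 epimers) | OC[C@@H](O)[C@H]1OC(C)(C)O[C@H]1C(O)c1oc(C/C=C\C/C=C\CC)cc1Br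
F4 | step 7 | 1‑C‑{3‑bromo‑5‑[(2Z,5Z)‑octa‑2,5‑dien‑1‑yl]furan‑2‑yl}‑5‑deoxy‑5‑iodo‑2,3‑O‑isopropylidene‑D‑ribitol (iodo diol, both C1 epimers) | IC[C@@H](O)[C@H]1OC(C)(C)O[C@H]1C(O)c1oc(C/C=C\C/C=C\CC)cc1Br
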